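## The problem

2,3,5,6-Tetrabromo-1H-indole 15 is a bare indole, a benzene ring fused to a pyrrole ring, in which four of the six ring CH positions carry bromine and nothing else is present. There is no stereocentre, so the whole problem is regiochemical: two bromines sit on the adjacent benzo carbons C5 and C6 and two on the pyrrole carbons C2 and C3. The first pair cannot be placed cleanly by electrophilic bromination of an indole, which reacts at C3, then at C2, and only then unselectively on the benzo ring; the second pair is easy to introduce, but a late double bromination of a free NH-indole invites over-bromination and oxidation to oxindoles. The product is delicate: 2-haloindoles with a free NH are hydrolysed by aqueous acid and are sensitive to light and excess oxidant, and the four C–Br bonds exclude zerovalent palladium, palladium-catalysed hydrogenolysis and organolithium reagents late in the route. The feature that opens a different entry is C2, an sp2 carbon bound to N1, to C3 and to bromine, which is the substitution pattern of the carbon of an N-aryl carbonimidoyl dibromide (ArN=CBr2) after one bromide has been replaced by carbon. If C3 arrives as a benzylic carbanion on the same benzene ring, the pyrrole ring closes across C2–C3 with the C2 bromine already in place, and the carboxyl group that made C3 nucleophilic can afterwards be exchanged for the C3 bromine by ipso substitution.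

## Retrosynthesis

The C3–Br bond of 15 is cut first and the bromine is replaced by a carboxyl group, giving 2,5,6-tribromo-1H-indole-3-carboxylic acid 14. A hydrogen at C3 would also brominate, but the carboxyl is needed anyway to make C3 a carbon nucleophile in the ring closure, and its ipso replacement leaves no question of position. 14 is no simpler in atom count, but it defers the labile 2,3-dibromo enamine unit to the last step. The forward reaction must deliver electrophilic bromine to C3 of an electron-poor indole and decarboxylate without touching N1 or the benzo ring.

14 is traced to its tert-butyl ester 13 by cleavage of the ester C–O bond. A methyl ester would have to be saponified on a 2-bromoindole-3-carboxylate, whose carbonyl is deactivated as a vinylogous carbamate while C2 is open to nucleophiles as a vinylogous acyl bromide. The tert-butyl ester is removed by acid instead, and earlier in the route it does not acylate the neighbouring aniline nitrogen. The forward step only has to expel the tert-butyl group.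

The C2–C3 bond of 13 is cut next, opening the pyrrole ring to the aryl carbonimidoyl dibromide 11. Cutting N1–C2 or C3–C3a would leave the C2 bromine to be introduced on a formed indole. Cutting C2–C3 lets C2 arrive with its bromine as the N=CBr2 carbon and C3 arrive as an ester-stabilized benzylic carbanion. The precursor is a monocyclic benzene with two ortho side chains. The forward reaction requires attack through the enolate carbon and not oxygen, displacement of only one bromide, and ring closure faster than intermolecular attack. It passes through the 3H-indole 12, which aromatizes.

11 is cut at both C–Br bonds of the imidoyl carbon to the isocyanide 9 and bromine 10. α-Addition of halogen to the divalent isocyanide carbon is the direct route to a carbonimidoyl dihalide, and no clean alternative exists for the dibromide. 9 carries no labile side-chain halogen and can be purified. The addition must outrun bromination at the benzylic position or on the ring, which the deactivated arene and the absence of base should ensure.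

9 is traced through its formamide 8 (dehydration) to the nitro ester 6 (N–CHO bond, then the N–O bonds), the aniline 7 being passed only in solution. Nitrogen is carried as a nitro group because it enters the ring that way and because the nitro group acidifies the benzylic methyl one stage earlier. The reduction must spare two aryl C–Br bonds, and the aniline must not close onto the ester.

6 is the tert-butyl ester of acid 5, and 5 is cut between the benzylic carbon and the carboxyl carbon to 1,2-dibromo-4-methyl-5-nitrobenzene 2 and dimethyl oxalate 3. The carboxyl carbon enters as an oxalyl unit by Reissert condensation, and the extra carbon of pyruvate 4 is removed by oxidative cleavage. This uses the acidity of the ortho-nitrotoluene methyl and avoids nitrobenzyl halide and cyanide chemistry, which tends to give dimers. The forward sequence needs C-acylation to beat attack of alkoxide on the bromine para to the nitro group.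

2 is cut at its C–N bond to 3,4-dibromotoluene 1. Of the three free positions of 1, the one ortho to methyl and para to the C3 bromine is favoured by both directors and is the least hindered. The two bromines that become C5 and C6 of the indole are thus bought with the starting material and are never installed on a heterocycle.

## Roads not taken

Alternative 1: The benzene ring is taken apart at C3a–C7a, C4–C5 and C6–C7, which leads to the ynamide-tethered diyne N-(but-3-yn-1-yl)-N-ethynyl-4-methylbenzenesulfonamide A1 and bis(trimethylsilyl)acetylene A2. In the forward sense the catalyst CpCo(CO)2 A3, a complex of monovalent cobalt, would cocyclize A1 with A2 in a (2+2+2) cyclotrimerization. This closes the benzene ring and the five-membered nitrogen ring in one operation and gives 1-tosyl-5,6-bis(trimethylsilyl)indoline A4. The two silyl groups of A4 mark C5 and C6 and would be exchanged for bromine by ipso-bromodesilylation. Oxidation of the indoline ring, removal of the sulfonyl group to 5,6-dibromo-1H-indole A5 and electrophilic dibromination of A5 at C3 and C2 would then give 15.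

- Merit: the 5,6-pattern is fixed by construction with no isomer to separate. This is better than the nitration of 1 in the chosen plan, where a minor regioisomer must be removed by crystallization.
- Weak points: five operations separate A4 from 15, and the second ipso substitution is slowed by the first bromine. The terminal ynamide A1 needs its own synthesis, and A3 has to be used with a large excess of A2 to keep the diyne from oligomerizing with itself. The pyrrole-ring bromines are still introduced last on a free NH-indole.
- Comparison: the chosen plan needs two operations after ring closure and places the C2 bromine by bond construction. Against the cleaner benzo-ring regiochemistry of this alternative it can only set that its isomer problem is met at the first and cheapest step.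

Alternative 2: Here C3a–C4 and C7–C7a are cut, so that the benzo ring comes from 3,4-dibromothiophene 1,1-dioxide A6 as a four-carbon diene and the nitrogen ring from the enecarbamate tert-butyl 2,3-dihydro-1H-pyrrole-1-carboxylate A7. An inverse-demand Diels–Alder addition of A6 to the double bond of A7, followed by cheletropic extrusion of the sulfonyl bridge, would give tert-butyl cis-5,6-dibromo-2,3,3a,7a-tetrahydroindole-1-carboxylate A8 (racemic, cis from the suprafacial addition). Dehydrogenation of the cyclohexadiene, oxidation of the indoline, carbamate removal to A5 and dibromination would complete the synthesis.

- Merits: both A6 and A7 are close to commercial materials, and the bromines at C5 and C6 are placed by the diene without any directing-group argument. The route could be two or three steps shorter than the chosen one, and its key step is better precedented than the ring closure proposed here.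
- Weak points: A8 is two dehydrogenations away from an indole, and its two stereocentres are made only to be destroyed. Aromatization of a dihydrobenzene carrying a carbamate nitrogen on an sp3 ring carbon can also occur by β-elimination of that nitrogen, which opens the five-membered ring. A6 dimerizes when the dienophile A7 is slow to react. The endgame is again the undirected dibromination of A5.
- Comparison: the chosen plan is longer and its key step less certain. It sets against this an arene that is aromatic from the first step, so no oxidation-level adjustment is needed, and four bromines each placed by a position-defined event.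

Alternative 3: The cut is made at C5–C6, the bond between the two bromine-bearing benzo carbons, which unfolds the benzene ring into the enediyne 4,5-dibromo-2,3-bis(bromoethynyl)-1-tosylpyrrole A9. Heating A9 with cyclohexa-1,4-diene A10 as hydrogen-atom donor would bring about a Bergman cycloaromatization. The two bromoalkyne termini join, and the diradical at C4 and C7 takes two hydrogen atoms from A10 to give 2,3,5,6-tetrabromo-1-tosylindole A11. A11 is one desulfonylation away from 15.

- Merit: on paper this is the most direct route, and in one respect it is better than the chosen plan. All four bromines are in place before the ring forms, and only the deprotection of A11 follows.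
- Weak points: an enediyne fused to a five-membered ring holds its alkyne termini further apart than a benzo-fused one, and terminal substituents add repulsion in the transition state, so high temperatures are expected. Under such conditions bromoalkynes polymerize. The aryl radicals at C4 and C7, each next to a C–Br bond, and the radicals derived from A10 open chain pathways for loss of bromine. A9 also needs two kinds of C–Br bond installed and preserved through alkyne coupling on a fully substituted pyrrole, a longer and less selective preparation than that of 11.
- Comparison: the chosen plan closes its ring by ionic chemistry at or below 0 °C, where no C–Br bond is at risk. It gives up the bromine-complete precursor and accepts one bromination after ring closure.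

Key step: step 7

## Route

Step 1
Reactants: 1 3,4-dibromotoluene (1,2-dibromo-4-methylbenzene)
Product: 2 1,2-dibromo-4-methyl-5-nitrobenzene (4,5-dibromo-2-nitrotoluene)
Conditions: fuming HNO3, conc. H2SO4, 0 °C → rt; recrystallization from EtOH
Reagents that add atoms: nitric acid, O[N+](=O)[O-]
Why: Electrophilic aromatic nitration; the position ortho to methyl and para to the C3 bromine is activated by both directors and is the least hindered, as in the nitration of the dichloro analogue, and minor isomers should be removed by crystallization.

Step 2
Reactants: 2 1,2-dibromo-4-methyl-5-nitrobenzene; 3 dimethyl oxalate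
Product: 5 2-(4,5-dibromo-2-nitrophenyl)acetic acid, via methyl 3-(4,5-dibromo-2-nitrophenyl)-2-oxopropanoate 4 (not isolated)
Conditions: KOMe, MeOH/Et2O, 0 °C → rt; then H2O, NaOH, 30% H2O2, 0–10 °C; HCl
Reagents that add atoms: dimethyl oxalate (3), COC(=O)C(=O)OC; hydrogen peroxide, OO
Why: Reissert condensation (Claisen-type acylation of the nitro-acidified benzylic methyl) gives the enolate of pyruvate 4, and alkaline peroxide then cleaves the α-keto acid (hydroperoxide adds to the ketone and the adduct fragments with decarboxylation), the classical route to 2-nitroarylacetic acids; fast deprotonation to the benzylic anion should shield the bromine para to nitro from methoxide.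

Step 3
Reactants: 5 2-(4,5-dibromo-2-nitrophenyl)acetic acid
Product: 6 tert-butyl 2-(4,5-dibromo-2-nitrophenyl)acetate
Conditions: tert-butyl 2,2,2-trichloroacetimidate, BF3·OEt2 (cat.), CH2Cl2/cyclohexane, rt
Reagents that add atoms: tert-butyl 2,2,2-trichloroacetimidate, CC(C)(C)OC(=N)C(Cl)(Cl)Cl
Why: Acid-catalysed tert-butylation of a carboxylic acid by the trichloroacetimidate; no base is present that could deprotonate the nitrobenzylic CH2, and the tert-butyl ester is chosen because it resists aminolysis at the aniline stage and is later removed by acid.

Step 4
Reactants: 6 tert-butyl 2-(4,5-dibromo-2-nitrophenyl)acetate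
Product: 8 tert-butyl 2-(4,5-dibromo-2-formamidophenyl)acetate, via tert-butyl 2-(2-amino-4,5-dibromophenyl)acetate 7 (not isolated)
Conditions: H2 (1 atm), 5% Pt/C (sulfided), EtOAc, rt; filter; then HCO2H/Ac2O (premixed), 0 °C → rt
Reagents that add atoms: acetic formic anhydride (from formic acid and acetic anhydride), CC(=O)OC=O
Why: Chemoselective nitro hydrogenation over sulfided platinum, which leaves aryl bromides intact, followed by N-formylation with the mixed anhydride at its formyl carbon; the tert-butyl ester should prevent the hydroxylamine and aniline stages from lactamizing to oxindoles.

Step 5
Reactants: 8 tert-butyl 2-(4,5-dibromo-2-formamidophenyl)acetate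
Product: 9 tert-butyl 2-(4,5-dibromo-2-isocyanophenyl)acetate
Conditions: POCl3, Et3N, THF, −20 → 0 °C; aq. Na2CO3
Reagents that add atoms: none
Why: Standard dehydration of an N-aryl formamide to the isocyanide (O-phosphorylation, then base-induced elimination); Et3N is too weak to enolize the arylacetate, so the ester and the isocyanide should coexist as in the parent ortho-isocyanophenylacetates.

Step 6
Reactants: 9 tert-butyl 2-(4,5-dibromo-2-isocyanophenyl)acetate; 10 bromine
Product: 11 tert-butyl 2-[4,5-dibromo-2-(dibromomethylideneamino)phenyl]acetate
Conditions: Br2 (1.0 equiv), CH2Cl2, −78 → 0 °C, dark; concentrate cold and use at once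
Reagents that add atoms: bromine (10), BrBr
Why: α-Addition of halogen to the divalent isocyanide carbon, the standard entry to carbonimidoyl dihalides; it should be much faster at low temperature than bromination of the deactivated ring or of the non-enolized benzylic position.

Step 7
Reactants: 11 tert-butyl 2-[4,5-dibromo-2-(dibromomethylideneamino)phenyl]acetate
Product: 13 tert-butyl 2,5,6-tribromo-1H-indole-3-carboxylate, via tert-butyl 2,5,6-tribromo-3H-indole-3-carboxylate 12 (not isolated)
Conditions: LiN(SiMe3)2 (2.2 equiv), THF (0.02 M), −78 → 0 °C, 11 added slowly to the base; aq. NH4Cl
Reagents that add atoms: none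
Why: Proposed new method: the first equivalent of the hindered amide base removes a benzylic proton (acidified by the ester, the ring bromines and the ortho N=CBr2 group), and the enolate carbon adds to the imidoyl carbon and expels one bromide (addition–elimination), forming C2–C3 and giving the 3H-indole 12, whose very acidic C3–H is removed by the second equivalent so that the product rests as the aromatic indolide of 13 until the quench. The closest known reaction types are the closure of ortho-hydroxy- and ortho-mercapto-aryl isocyanide dihalides to 2-halobenzoxazoles and 2-halobenzothiazoles, the base-mediated cyclization of ortho-isocyanoarylacetates to indole-3-carboxylates, and the 5-endo-trig closure of ortho-functionalized β,β-difluorostyrenes to 2-fluoro heterocycles. The one ring closed, the pyrrole ring, forms in a 5-(enolexo)-endo-trig mode if addition to C=N is direct, a formally disfavoured mode made feasible by the strongly polarized C=N bond with two leaving groups; if bromide ionizes first to an N-aryl bromonitrilium ion, the closure becomes the favoured 5-endo-dig mode. No stereocentre persists, since C3 of 12 is a transient racemic centre erased by deprotonation. Carbon rather than oxygen attack is required and is secured by ring size, because carbon attack gives the five-membered ring and oxygen attack a seven-membered ketene acetal. Single rather than double bromide displacement is required and is secured because the indolide is no longer an imidoyl electrophile at C2. Ring closure must also beat attack of the base or of a second enolate on N=CBr2, which the bulk of the silylamide, the low temperature and the slow addition at high dilution are meant to ensure.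

Step 8
Reactants: 13 tert-butyl 2,5,6-tribromo-1H-indole-3-carboxylate
Product: 14 2,5,6-tribromo-1H-indole-3-carboxylic acid
Conditions: CF3CO2H/CH2Cl2 (1:3), 0 °C → rt; evaporate with toluene
Reagents that add atoms: none
Why: Acidolysis of a tert-butyl ester through the tert-butyl cation; no nucleophile is present that could attack C2, and the three bromines make C3 protonation, and hence premature decarboxylation, unfavourable.

Step 9
Reactants: 14 2,5,6-tribromo-1H-indole-3-carboxylic acid
Product: 15 2,3,5,6-tetrabromo-1H-indole
Conditions: NBS (1.05 equiv), LiOAc (cat.), DMF, 0 °C → rt, dark; aq. Na2S2O3
Reagents that add atoms: N-bromosuccinimide, O=C1CCC(=O)N1Br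
Why: Ipso-bromodecarboxylation (Hunsdiecker-type halodecarboxylation of an electron-rich heteroaromatic acid): electrophilic bromine attacks C3, the enamine carbon, and the 3-bromo-3H-indole-3-carboxylate rearomatizes by decarboxylation; C3 is the only open pyrrole position and C4 and C7 are deactivated.

## Compound list

1 | 3,4-dibromotoluene (1,2-dibromo-4-methylbenzene) | Cc1ccc(Br)c(Br)c1 | starting material
2 | 1,2-dibromo-4-methyl-5-nitrobenzene | Cc1cc(Br)c(Br)cc1[N+](=O)[O-] | intermediate
3 | dimethyl oxalate | COC(=O)C(=O)OC | starting material
4 | methyl 3-(4,5-dibromo-2-nitrophenyl)-2-oxopropanoate (formed as its potassium enolate, not isolated) | COC(=O)C(=O)Cc1cc(Br)c(Br)cc1[N+](=O)[O-] | intermediate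
5 | 2-(4,5-dibromo-2-nitrophenyl)acetic acid | OC(=O)Cc1cc(Br)c(Br)cc1[N+](=O)[O-] | intermediate
6 | tert-butyl 2-(4,5-dibromo-2-nitrophenyl)acetate | CC(C)(C)OC(=O)Cc1cc(Br)c(Br)cc1[N+](=O)[O-] | intermediate
7 | tert-butyl 2-(2-amino-4,5-dibromophenyl)acetate (not isolated) | CC(C)(C)OC(=O)Cc1cc(Br)c(Br)cc1N | intermediate
8 | tert-butyl 2-(4,5-dibromo-2-formamidophenyl)acetate | CC(C)(C)OC(=O)Cc1cc(Br)c(Br)cc1NC=O | intermediate
9 | tert-butyl 2-(4,5-dibromo-2-isocyanophenyl)acetate | CC(C)(C)OC(=O)Cc1cc(Br)c(Br)cc1[N+]#[C-] | intermediate
10 | bromine | BrBr | starting material
11 | tert-butyl 2-[4,5-dibromo-2-(dibromomethylideneamino)phenyl]acetate | CC(C)(C)OC(=O)Cc1cc(Br)c(Br)cc1N=C(Br)Br | intermediate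
12 | tert-butyl 2,5,6-tribromo-3H-indole-3-carboxylate (racemic, transient, not isolated) | CC(C)(C)OC(=O)C1C(Br)=Nc2cc(Br)c(Br)cc12 | intermediate
13 | tert-butyl 2,5,6-tribromo-1H-indole-3-carboxylate | CC(C)(C)OC(=O)c1c(Br)[nH]c2cc(Br)c(Br)cc12 | intermediate
14 | 2,5,6-tribromo-1H-indole-3-carboxylic acid | OC(=O)c1c(Br)[nH]c2cc(Br)c(Br)cc12 | intermediate
15 | 2,3,5,6-tetrabromo-1H-indole | Brc1cc2[nH]c(Br)c(Br)c2cc1Br | target

## Step count and least certain steps

Total: 9 steps. Longest linear sequence: 9 steps, from 1 to 15; the route is fully linear.

Step 7 (key step, proposed new method). The most likely failure is that the enolate or the base reacts elsewhere instead of closing the ring. One path is halophilic attack on a bromine of N=CBr2, which would transfer bromine to the benzylic carbon and regenerate the isocyanide function. Another is addition of the silylamide or of a second enolate to the imidoyl carbon, leading to amidine or oligomer formation. Both are plausible because the imidoyl carbon is shielded by two bromines and direct closure is a 5-endo-trig process. The fallback uses known chemistry, sets out from 9 and returns at 15. Isocyanide 9 is cyclized with catalytic Cu2O in toluene at 60 °C, or with NaH in THF, the known 5-endo-dig closure of ortho-isocyanoarylacetates onto the isocyanide carbon, to tert-butyl 5,6-dibromo-1H-indole-3-carboxylate F1. CF3CO2H removes the tert-butyl group to give 5,6-dibromo-1H-indole-3-carboxylic acid F2. Two equivalents of NBS in DMF then effect ipso-bromodecarboxylation to 3,5,6-tribromo-1H-indole F3 and, in the same flask, electrophilic bromination at C2 to give 15. The C2 bromine then comes from a late electrophilic substitution instead of from the imidoyl carbon.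

Step 6. The most likely failure is loss of the adduct before it can be used: reversal to isocyanide and bromine on concentration, hydrolysis by traces of water, or benzylic bromination if acid builds up. Aryl carbonimidoyl dibromides are less robust than the dichlorides. The fallback sets out from 5 and returns at 14, taking the C2 bromine from a lactam carbonyl. Reduction of 5 with Fe powder in AcOH at 80 °C, with spontaneous lactamization, gives 5,6-dibromo-1,3-dihydro-2H-indol-2-one F4. Vilsmeier–Haack bromoformylation (POBr3, DMF, CHCl3, reflux) gives 2,5,6-tribromo-1H-indole-3-carbaldehyde F5. Pinnick oxidation (NaClO2, NaH2PO4, 2-methyl-2-butene, t-BuOH/THF/H2O) gives 14.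

Step 9. The most likely failure is slow ipso attack at the electron-poor C3, so that N-bromination or oxidative addition across C2–C3 followed by hydrolysis on work-up competes with decarboxylation. The fallback sets out from 14 and returns at 15 by separating the two events. Silver-catalysed protodecarboxylation (Ag2CO3 cat., AcOH, DMSO, 100 °C) gives 2,5,6-tribromo-1H-indole F6. Ordinary electrophilic bromination of its C3–H with NBS in DMF at 0 °C then gives 15.

Step 2. The most likely failure is displacement of the bromine para to the nitro group by methoxide (SNAr) or oxidative dimerization of the nitrobenzyl anion before acylation, with incomplete peroxide cleavage as a lesser risk. The fallback sets out from 2 and returns at 5. Aminomethylenation as in the first stage of the Leimgruber–Batcho indole synthesis (Me2NCH(OMe)2, pyrrolidine, DMF, 100 °C) gives (E)-1-[2-(4,5-dibromo-2-nitrophenyl)ethenyl]pyrrolidine F7. Hydrolysis (aq. HCl, THF) gives 2-(4,5-dibromo-2-nitrophenyl)acetaldehyde F8, and Pinnick oxidation (NaClO2, NaH2PO4, 2-methyl-2-butene) gives 5.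

## Further compounds

F1 | step 7 | tert-butyl 5,6-dibromo-1H-indole-3-carboxylate | CC(C)(C)OC(=O)c1c[nH]c2cc(Br)c(Br)cc12
F2 | step 7 | 5,6-dibromo-1H-indole-3-carboxylic acid | OC(=O)c1c[nH]c2cc(Br)c(Br)cc12
F3 | step 7 | 3,5,6-tribromo-1H-indole | Brc1c[nH]c2cc(Br)c(Br)cc12
F4 | step 6 | 5,6-dibromo-1,3-dihydro-2H-indol-2-one | O=C1Cc2cc(Br)c(Br)cc2N1
F5 | step 6 | 2,5,6-tribromo-1H-indole-3-carbaldehyde | O=Cc1c(Br)[nH]c2cc(Br)c(Br)cc12
F6 | step 9 | 2,5,6-tribromo-1H-indole | Brc1cc2cc(Br)[nH]c2cc1Br
F7 | step 2 | (E)-1-[2-(4,5-dibromo-2-nitrophenyl)ethenyl]pyrrolidine | [O-][N+](=O)c1cc(Br)c(Br)cc1/C=C/N1CCCC1
F8 | step 2 | 2-(4,5-dibromo-2-nitrophenyl)acetaldehyde | O=CCc1cc(Br)c(Br)cc1[N+](=O)[O-]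
A1 | alternative 1 | N-(but-3-yn-1-yl)-N-ethynyl-4-methylbenzenesulfonamide | Cc1ccc(cc1)S(=O)(=O)N(C#C)CCC#C
A2 | alternative 1 | bis(trimethylsilyl)acetylene | C[Si](C)(C)C#C[Si](C)(C)C
A3 | alternative 1 | cyclopentadienylcobalt dicarbonyl, CpCo(CO)2 | [Co+].[C-]#[O+].[C-]#[O+].c1cc[cH-]c1
A4 | alternative 1 | 1-tosyl-5,6-bis(trimethylsilyl)indoline | Cc1ccc(cc1)S(=O)(=O)N1CCc2cc([Si](C)(C)C)c([Si](C)(C)C)cc12
A5 | alternative 1 | 5,6-dibromo-1H-indole | Brc1cc2cc[nH]c2cc1Br
A6 | alternative 2 | 3,4-dibromothiophene 1,1-dioxide | O=S1(=O)C=C(Br)C(Br)=C1
A7 | alternative 2 | tert-butyl 2,3-dihydro-1H-pyrrole-1-carboxylate | CC(C)(C)OC(=O)N1CCC=C1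
A8 | alternative 2 | tert-butyl cis-5,6-dibromo-2,3,3a,7a-tetrahydroindole-1-carboxylate (racemic, one enantiomer drawn) | CC(C)(C)OC(=O)N1CC[C@H]2C=C(Br)C(Br)=C[C@@H]12
A9 | alternative 3 | 4,5-dibromo-2,3-bis(bromoethynyl)-1-tosylpyrrole | Cc1ccc(cc1)S(=O)(=O)n1c(Br)c(Br)c(C#CBr)c1C#CBr
A10 | alternative 3 | cyclohexa-1,4-diene | C1=CCC=CC1
A11 | alternative 3 | 2,3,5,6-tetrabromo-1-tosylindole | Cc1ccc(cc1)S(=O)(=O)n1c(Br)c(Br)c2cc(Br)c(Br)cc12
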